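## Retrosynthetic overview

1. Target 22 ← acetonide acid 21 ← cross-metathesis of a C-1 allyl group with methacrolein, then Pinnick oxidation; the C-2 ketone comes from a silyl-protected carbinol.
2. The (E)-heptenyl diene and the CH2OH ← reduction of a fused unsaturated δ-lactone and dehydration of its carbinol; all ten carbons of (R)-massoia lactone 5 end up in the target.
3. The cis-epoxy alcohol ← hydroxyl-directed epoxidation of the allylic alcohol obtained by 1,2-reduction of an enone.
4. The cyclohexenone ← Diels–Alder reaction of 4-allyl-2-silyloxyfuran 4 with 5; the lactone stereocentre fixes the ring fusion, which fixes the carbinol, which fixes the oxirane.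
5. Ring order: carbocycle (step 3), then oxirane (step 5); diene 4 ← 4-bromofuranone 1 + allylstannane 2.

Assumption: natural (R)-(−)-massoia lactone of high enantiomeric purity is used as bought; compounds 6–12 are named with isochromene numbering and 13–22 with 7-oxabicyclo[4.1.0]hept-3-ene numbering. The route is designed on paper and has not been run; the stereochemical outcomes of steps 3–5 rest on the models stated in each Why line.

## Route

Step 1
Reactants: 1 4-bromofuran-2(5H)-one; 2 allyltributylstannane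
Product: 3 4-allylfuran-2(5H)-one
Conditions: Pd(PPh3)4 (5 mol%), toluene, 90 °C
Reagents that add atoms: none
Why: Stille cross-coupling of the vinylogous acyl bromide with the allyl stannane; no stereocentre is formed.

Step 2
Reactants: 3 4-allylfuran-2(5H)-one
Product: 4 4-allyl-2-(tert-butyldimethylsilyloxy)furan
Conditions: TBSOTf, Et3N, CH2Cl2, 0 °C
Reagents that add atoms: tert-butyldimethylsilyl trifluoromethanesulfonate, CC(C)(C)[Si](C)(C)OS(=O)(=O)C(F)(F)F
Why: Soft enolisation and O-silylation (silyl dienol ether formation) at the γ-CH2 is driven by aromatisation to the 2-silyloxyfuran; no stereocentre.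

Step 3
Reactants: 4 4-allyl-2-(tert-butyldimethylsilyloxy)furan; 5 (R)-massoia lactone
Product: 7 (3R)-6-allyl-5-(tert-butyldimethylsilyloxy)-3-pentyl-3,4,4a,5-tetrahydro-1H-isochromene-1,8(8aH)-dione (cis-fused), via bridged silyl ketal cycloadduct 6 (not isolated)
Conditions: toluene, 100 °C, sealed tube (or neat, 12 kbar, 25 °C)
Reagents that add atoms: none
Why: Normal-demand Diels–Alder [4+2] cycloaddition in which the unsubstituted furan α-carbon bonds to the lactone β-carbon and the silyloxy carbon to the α-carbon, the diene adds suprafacially to the lactone face anti to the pentyl group (cis ring fusion set by the bought C-3 centre), and the bridged silyl ketal 6 collapses with O-to-O silyl shift to the γ-silyloxy enone; the C-5 carbinol centre (endo adduct shown) does not matter because it becomes the ketone in step 11.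

Step 4
Reactants: 7 cis-fused silyloxy keto lactone
Product: 8 (3R)-6-allyl-5-(tert-butyldimethylsilyloxy)-8-hydroxy-3-pentyl-3,4,4a,5,8,8a-hexahydro-1H-isochromen-1-one
Conditions: NaBH4, CeCl3·7H2O, MeOH, −78 °C
Reagents that add atoms: none
Why: Luche 1,2-reduction in which hydride attacks the enone carbonyl from the convex face of the cis-fused bicycle, anti to the lactone ring, so the C-8 hydroxyl ends up cis to the lactone carbonyl carbon (trans to H-8a), as is usual for cyclic β-keto esters.

Step 5
Reactants: 8 allylic alcohol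
Product: 9 6,7-epoxide of 8 with the oxirane oxygen cis to 8-OH
Conditions: VO(acac)2 (5 mol%), t-BuOOH, CH2Cl2, 0 °C to rt
Reagents that add atoms: tert-butyl hydroperoxide, CC(C)(C)OO
Why: Vanadium-catalysed hydroxyl-directed epoxidation delivers oxygen syn to the allylic C-8 hydroxyl, setting both oxirane centres cis to it, and leaves the isolated terminal alkene alone.

Step 6
Reactants: 9 epoxy hydroxy lactone
Product: 12 (3R)-6-allyl-5-(tert-butyldimethylsilyloxy)-6,7-epoxy-8-hydroxy-3-pentyl-3,4,5,6,7,8-hexahydro-1H-isochromen-1-one (C4a=C8a alkene), via α-phenylselanyl lactone 10 (not isolated), via selenoxide 11 (not isolated)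
Conditions: LiN(iPr)2 (2.2 equiv), THF, −78 °C; PhSeBr; then H2O2, pyridine, CH2Cl2, 0 °C to rt
Reagents that add atoms: none
Why: Fráter–Seebach-type dianion selenenylation α to the lactone on the face anti to the alkoxide (cis to H-4a), followed by selenoxide syn-elimination toward C-4a and away from the carbinol carbon, removes the two ring-fusion centres and leaves the three oxygenated ring centres untouched.

Step 7
Reactants: 12 unsaturated epoxy lactone
Product: 13 (2R)-1-[1-allyl-2-(tert-butyldimethylsilyloxy)-5-hydroxy-4-(hydroxymethyl)-7-oxabicyclo[4.1.0]hept-3-en-3-yl]heptan-2-ol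
Conditions: iBu2AlH (5 equiv), CH2Cl2, −78 to −20 °C; aq. potassium sodium tartrate work-up
Reagents that add atoms: none
Why: Hydride 1,2-reduction of the conjugated lactone gives the allylic primary alcohol and the side-chain secondary alcohol at a temperature where the epoxy alcohol is not opened; no stereocentre changes.

Step 8
Reactants: 13 epoxy triol
Product: 14 acetonide of 13 spanning 5-O and the 4-CH2O group (1,3-dioxane), side-chain 2-OH free
Conditions: 2,2-dimethoxypropane, PPTS (cat.), CH2Cl2, rt
Reagents that add atoms: 2,2-dimethoxypropane, COC(C)(C)OC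
Why: Acid-catalysed transacetalisation in which only the 1,3-related primary and secondary hydroxyls can close a six-membered isopropylidene acetal, so the side-chain alcohol stays free.

Step 9
Reactants: 14 acetonide alcohol
Product: 16 acetonide-protected 1-allyl-2-(tert-butyldimethylsilyloxy)-3-[(E)-hept-1-enyl] epoxy cyclohexene, via secondary mesylate 15 (not isolated)
Conditions: MsCl, Et3N, CH2Cl2, 0 °C; then DBU, toluene, 80 °C
Reagents that add atoms: none
Why: Mesylation of the only free hydroxyl and E2 elimination toward the allylic CH2 gives the conjugated (E)-diene; the bought carbinol centre is erased here, after it has controlled the ring stereocentres.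

Step 10
Reactants: 16 silyl ether diene
Product: 17 the corresponding C-2 alcohol
Conditions: Bu4NF, AcOH (1:1), THF, 0 °C to rt
Reagents that add atoms: none
Why: Fluoride desilylation, buffered so that no free alkoxide can start a Payne rearrangement of the neighbouring oxirane.

Step 11
Reactants: 17 allylic alcohol
Product: 18 acetonide-protected 1-allyl-3-[(E)-hept-1-enyl]-7-oxabicyclo[4.1.0]hept-3-en-2-one
Conditions: Dess–Martin periodinane, CH2Cl2, 0 °C to rt
Reagents that add atoms: none
Why: Dess–Martin oxidation of the secondary allylic alcohol to the dienone; oxirane and acetal are inert and the carbinol centre of unsettled configuration disappears.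

Step 12
Reactants: 18 allyl dienone; 19 methacrolein
Product: 20 acetonide-protected dienone with a 1-[(E)-3-formylbut-2-enyl] side chain
Conditions: second-generation Grubbs catalyst (5 mol%), methacrolein (excess), CH2Cl2, 40 °C
Reagents that add atoms: none
Why: Olefin cross-metathesis in which the unhindered monosubstituted alkene reacts much faster than the hindered conjugated internal diene, and methacrolein gives the trisubstituted (E)-enal.

Step 13
Reactants: 20 enal
Product: 21 acetonide of the target acid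
Conditions: NaClO2, NaH2PO4, 2-methyl-2-butene, t-BuOH/H2O, 0 °C to rt
Reagents that add atoms: sodium chlorite, [Na+].[O-]Cl=O
Why: Pinnick oxidation converts the enal to the enoic acid without touching the alkenes, ketone or oxirane, with 2-methyl-2-butene trapping the hypochlorite.

Step 14
Reactants: 21 acetonide acid
Product: 22 (E)-4-[(1S,5S,6S)-3-[(E)-hept-1-enyl]-5-hydroxy-4-(hydroxymethyl)-2-oxo-7-oxabicyclo[4.1.0]hept-3-en-1-yl]-2-methylbut-2-enoic acid
Conditions: Amberlyst-15, THF/H2O (4:1), rt
Reagents that add atoms: none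
Why: Mild acid-catalysed acetal hydrolysis frees the 1,3-diol; the epoxy ketone survives and the (E)-enoic acid cannot reach the oxirane.

## Compound list

1 | 4-bromofuran-2(5H)-one | O=C1C=C(Br)CO1 | starting material
2 | allyltributylstannane | C=CC[Sn](CCCC)(CCCC)CCCC | starting material
3 | 4-allylfuran-2(5H)-one | O=C1C=C(CC=C)CO1 | intermediate
4 | 4-allyl-2-(tert-butyldimethylsilyloxy)furan | C=CCc1coc(O[Si](C)(C)C(C)(C)C)c1 | intermediate
5 | (R)-(−)-massoia lactone, (6R)-6-pentyl-5,6-dihydro-2H-pyran-2-one | CCCCC[C@@H]1CC=CC(=O)O1 | starting material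
6 | endo Diels–Alder adduct: (3R)-3-pentyl δ-lactone cis-fused to a 7-oxabicyclo[2.2.1]hept-5-ene; OTBS on the ketal bridgehead next to the lactone α-carbon, allyl on the alkene carbon next to the CH bridgehead, oxygen bridge syn to the ring-fusion hydrogens | CCCCC[C@@H]1C[C@H]2[C@@H]3O[C@@](O[Si](C)(C)C(C)(C)C)(C=C3CC=C)[C@H]2C(=O)O1 | intermediate
7 | (3R)-6-allyl-5-(tert-butyldimethylsilyloxy)-3-pentyl-3,4,4a,5-tetrahydro-1H-isochromene-1,8(8aH)-dione; cis ring fusion, H-4a and H-8a on the lactone face that carries the pentyl group, 5-OTBS cis to H-4a | CCCCC[C@@H]1C[C@H]2[C@H](O[Si](C)(C)C(C)(C)C)C(CC=C)=CC(=O)[C@H]2C(=O)O1 | intermediate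
8 | (3R)-6-allyl-5-(tert-butyldimethylsilyloxy)-8-hydroxy-3-pentyl-3,4,4a,5,8,8a-hexahydro-1H-isochromen-1-one; 8-OH trans to H-8a | CCCCC[C@@H]1C[C@H]2[C@H](O[Si](C)(C)C(C)(C)C)C(CC=C)=C[C@@H](O)[C@H]2C(=O)O1 | intermediate
9 | 6,7-epoxide of 8; oxirane oxygen cis to 8-OH, allyl on C-6 | CCCCC[C@@H]1C[C@H]2[C@H](O[Si](C)(C)C(C)(C)C)[C@@]3(CC=C)O[C@H]3[C@@H](O)[C@H]2C(=O)O1 | intermediate
10 | 8a-phenylselanyl derivative of 9; selenium on the face of the former H-8a | CCCCC[C@@H]1C[C@H]2[C@H](O[Si](C)(C)C(C)(C)C)[C@@]3(CC=C)O[C@H]3[C@@H](O)[C@@]2([Se]c4ccccc4)C(=O)O1 | intermediate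
11 | selenoxide of 10 | CCCCC[C@@H]1C[C@H]2[C@H](O[Si](C)(C)C(C)(C)C)[C@@]3(CC=C)O[C@H]3[C@@H](O)[C@@]2([Se](=O)c4ccccc4)C(=O)O1 | intermediate
12 | (3R)-6-allyl-5-(tert-butyldimethylsilyloxy)-6,7-epoxy-8-hydroxy-3-pentyl-3,4,5,6,7,8-hexahydro-1H-isochromen-1-one; C4a=C8a alkene, oxirane oxygen and 8-OH cis, 5-OTBS trans to them | CCCCC[C@@H]1CC2=C(C(=O)O1)[C@H](O)[C@@H]3O[C@]3(CC=C)[C@H]2O[Si](C)(C)C(C)(C)C | intermediate
13 | (2R)-1-[1-allyl-2-(tert-butyldimethylsilyloxy)-5-hydroxy-4-(hydroxymethyl)-7-oxabicyclo[4.1.0]hept-3-en-3-yl]heptan-2-ol; 5-OH cis and 2-OTBS trans to the oxirane oxygen | CCCCC[C@@H](O)CC1=C(CO)[C@H](O)[C@@H]2O[C@]2(CC=C)[C@H]1O[Si](C)(C)C(C)(C)C | intermediate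
14 | isopropylidene acetal of 13 across 5-O and the 4-CH2O group; side-chain (2R)-OH free | CCCCC[C@@H](O)CC1=C2COC(C)(C)O[C@@H]2[C@@H]3O[C@]3(CC=C)[C@H]1O[Si](C)(C)C(C)(C)C | intermediate
15 | side-chain methanesulfonate of 14 | CCCCC[C@@H](OS(C)(=O)=O)CC1=C2COC(C)(C)O[C@@H]2[C@@H]3O[C@]3(CC=C)[C@H]1O[Si](C)(C)C(C)(C)C | intermediate
16 | acetonide-protected 1-allyl-2-(tert-butyldimethylsilyloxy)-3-[(E)-hept-1-enyl]-7-oxabicyclo[4.1.0]hept-3-ene | CCCCC/C=C/C1=C2COC(C)(C)O[C@@H]2[C@@H]3O[C@]3(CC=C)[C@H]1O[Si](C)(C)C(C)(C)C | intermediate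
17 | C-2 alcohol from 16 | CCCCC/C=C/C1=C2COC(C)(C)O[C@@H]2[C@@H]3O[C@]3(CC=C)[C@H]1O | intermediate
18 | acetonide-protected 1-allyl-3-[(E)-hept-1-enyl]-7-oxabicyclo[4.1.0]hept-3-en-2-one | CCCCC/C=C/C1=C2COC(C)(C)O[C@@H]2[C@@H]3O[C@]3(CC=C)C1=O | intermediate
19 | methacrolein | CC(=C)C=O | starting material
20 | acetonide-protected dienone with a 1-[(E)-3-formylbut-2-enyl] side chain | CCCCC/C=C/C1=C2COC(C)(C)O[C@@H]2[C@@H]3O[C@]3(C/C=C(\C)C=O)C1=O | intermediate
21 | acetonide of the target acid | CCCCC/C=C/C1=C2COC(C)(C)O[C@@H]2[C@@H]3O[C@]3(C/C=C(\C)C(=O)O)C1=O | intermediate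
22 | (E)-4-[(1S,5S,6S)-3-[(E)-hept-1-enyl]-5-hydroxy-4-(hydroxymethyl)-2-oxo-7-oxabicyclo[4.1.0]hept-3-en-1-yl]-2-methylbut-2-enoic acid | CCCCC/C=C/C1=C(CO)[C@H](O)[C@@H]2O[C@]2(C/C=C(\C)C(=O)O)C1=O | target

## Step count and risks

Total step count: 14. Longest linear sequence: 14 steps (1 → 22); 2, 5 and 19 are used as bought.

Three steps most likely to fail:

**Step 3 (cycloaddition).** The unsaturated δ-lactone is a weak dienophile, and the γ-silyloxy enone could lose silanol and aromatise. Fallback: make the same two bonds anionically, setting out from 3 (with 5). The lithium dienolate of 3 (LiN(SiMe3)2, THF, −78 to 0 °C) adds through its γ-carbon to the β-carbon of 5, anti to the pentyl group. The resulting lactone enolate closes onto the butenolide carbonyl, which opens to the hydroxy keto lactone F1 (Michael–Dieckmann annulation). Silylation (TBSOTf, 2,6-lutidine) brings the material back to the route at 7, together with its C-5 epimer, which converges at 18.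

**Step 9 (elimination).** The E2 reaction could go the wrong way, or the silyl ether oxygen could displace the mesylate. Fallback: form the diene while the lactone is still intact, setting out from 12. KN(SiMe3)2 (THF, −78 °C) removes a γ-proton of the unsaturated δ-lactone, and vinylogous E1cB loss of the carboxylate (the parasorbic-to-sorbic acid opening) gives the (E)-heptenyl dienoic acid F2. TMSCHN2 gives the methyl ester F3, iBu2AlH at −78 °C gives the diol F4, and 2,2-dimethoxypropane/PPTS returns to the route at 16.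

**Step 12 (cross-metathesis).** The ruthenium carbene could attack the conjugated heptenyl diene. Fallback: do the metathesis before the diene exists, setting out from 14. Cross-metathesis of 14 with 19 (second-generation Grubbs catalyst) gives the hydroxy enal F5. Neutral syn-dehydration with the Burgess reagent (toluene, 60 °C), which spares the base-sensitive enal, gives the diene enal F6. Bu4NF/AcOH gives the allylic alcohol F7, and Dess–Martin oxidation returns to the route at 20.

## Further compounds

F1 | step 3 | 6-allyl-5-hydroxy-3-pentyl-3,4,4a,5-tetrahydro-1H-isochromene-1,8(8aH)-dione, cis-fused, (3R), both C-5 epimers | CCCCC[C@@H]1C[C@H]2C(O)C(CC=C)=CC(=O)[C@H]2C(=O)O1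
F2 | step 9 | 1-allyl-2-(tert-butyldimethylsilyloxy)-3-[(E)-hept-1-enyl]-5-hydroxy-7-oxabicyclo[4.1.0]hept-3-ene-4-carboxylic acid | CCCCC/C=C/C1=C(C(=O)O)[C@H](O)[C@@H]2O[C@]2(CC=C)[C@H]1O[Si](C)(C)C(C)(C)C
F3 | step 9 | methyl ester of F2 | CCCCC/C=C/C1=C(C(=O)OC)[C@H](O)[C@@H]2O[C@]2(CC=C)[C@H]1O[Si](C)(C)C(C)(C)C
F4 | step 9 | 1-allyl-2-(tert-butyldimethylsilyloxy)-3-[(E)-hept-1-enyl]-4-(hydroxymethyl)-7-oxabicyclo[4.1.0]hept-3-en-5-ol | CCCCC/C=C/C1=C(CO)[C@H](O)[C@@H]2O[C@]2(CC=C)[C@H]1O[Si](C)(C)C(C)(C)C
F5 | step 12 | analogue of 14 with a 1-[(E)-3-formylbut-2-enyl] side chain | CCCCC[C@@H](O)CC1=C2COC(C)(C)O[C@@H]2[C@@H]3O[C@]3(C/C=C(\C)C=O)[C@H]1O[Si](C)(C)C(C)(C)C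
F6 | step 12 | analogue of 16 with a 1-[(E)-3-formylbut-2-enyl] side chain | CCCCC/C=C/C1=C2COC(C)(C)O[C@@H]2[C@@H]3O[C@]3(C/C=C(\C)C=O)[C@H]1O[Si](C)(C)C(C)(C)C
F7 | step 12 | analogue of 17 with a 1-[(E)-3-formylbut-2-enyl] side chain | CCCCC/C=C/C1=C2COC(C)(C)O[C@@H]2[C@@H]3O[C@]3(C/C=C(\C)C=O)[C@H]1O
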